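**Strategy.** The 14-membered carbocycle (ring A, C1–C14) is disconnected at C9–C10. The key step exploits the exocyclic C19=C8–C9 allyl unit on oxolane ring B (C4–O–C7): it is substituted only at its central carbon C8, so its two CH2 termini are equivalent, while C10 lies next to the C11 carbonyl. Zerovalent palladium ionises a C9 aryl ether and the C10 carbanion of a β-keto sulfone closes ring A in one operation, leaving the C8=C19 methylene in place. The precursor is the seco compound in which the seven-membered lactone (ring C, C16–O–C12) and ring B are complete, C2 is silylated and C12 carries the phenylsulfonylacetyl group.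

Key step: step 23

Remark on numbering: cembrane locants are used. Ring A = C1–C14; C15/C16 = lactone CH2/C=O on C1, O-linked to C12; C17 = methylene on C15; C18, C20 = methyls on C4, C12; C19 = methylene on C8. Macrocycles are named as 4,7-epoxycembran-16,12-olides. Abbreviations: TBS = tert-butyldimethylsilyl, TBDPS = tert-butyldiphenylsilyl, TES = triethylsilyl, RB = (2S,5R)-5-[3-(4-methoxyphenoxy)prop-1-en-2-yl]-2-methyloxolan-2-yl.

Remark on the chemistry: the given stereodescriptors were checked and map onto the target (1R,2S,4S,7R,11S,12S); (S)-citramalic acid delivers 12S unchanged. It is assumed that the L-fructose-derived Shi ketone and (R,R)-ProPhenol are purchased.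

**Route**

Step 1
Reactants: 1 geraniol
Product: 2 (2S,3S)-2,3-epoxygeraniol
Conditions: Ti(OiPr)4 (5 mol %), L-(+)-diethyl tartrate (6 mol %), t-BuOOH, 4 Å MS, CH2Cl2, −20 °C
Reagents that add atoms: tert-butyl hydroperoxide, CC(C)(C)OO
Why: Katsuki–Sharpless asymmetric epoxidation of an E-trisubstituted allylic alcohol, in which the L-(+)-tartrate complex should deliver oxygen to the face that gives the (2S,3S)-epoxide and so fixes the future C4 as S.

Step 2
Reactants: 2 (2S,3S)-2,3-epoxygeraniol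
Product: 3 (3S)-3,7-dimethyloct-6-ene-1,3-diol
Conditions: NaAlH2(OCH2CH2OMe)2, THF, 0 °C
Reagents that add atoms: none
Why: Hydroxyl-directed reductive opening of a 2,3-epoxy alcohol, in which the oxygen-bound aluminium hydride should deliver hydride to the carbinol-proximal epoxide carbon and leave the tertiary C–O centre untouched.

Step 3
Reactants: 3 (3S)-3,7-dimethyloct-6-ene-1,3-diol
Product: 4 (3S)-1-(TBDPS-oxy)-3,7-dimethyloct-6-en-3-ol
Conditions: TBDPSCl, imidazole, CH2Cl2, 0 °C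
Reagents that add atoms: tert-butyl(chloro)diphenylsilane, CC(C)(C)[Si](Cl)(c1ccccc1)c1ccccc1
Why: Chemoselective silylation of the primary hydroxyl, the tertiary one being too hindered for this chlorosilane.

Step 4
Reactants: 4 (3S)-1-(TBDPS-oxy)-3,7-dimethyloct-6-en-3-ol
Product: 6 2-[(2R,5S)-5-[2-(TBDPS-oxy)ethyl]-5-methyloxolan-2-yl]propan-2-ol, via epoxide 5 (not isolated)
Conditions: L-fructose-derived Shi ketone (30 mol %), KHSO5 (as 2KHSO5·KHSO4·K2SO4), K2CO3, Bu4NHSO4, MeCN/CH2(OMe)2/aq. Na2B4O7 buffer, 0 °C; then camphorsulfonic acid (10 mol %), CH2Cl2, 0 °C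
Reagents that add atoms: potassium peroxymonosulfate, [K+].[O-]S(=O)(=O)OO
Why: Shi asymmetric epoxidation with the enantiomeric (L-series) ketone should give the (S)-epoxide, and acid-catalysed 5-exo-tet opening by the tertiary hydroxyl with inversion then sets C7 as R with the two carbon chains cis on ring B (the minor 6-endo tetrahydropyran is removed by chromatography).

Step 5
Reactants: 6 2-[(2R,5S)-5-[2-(TBDPS-oxy)ethyl]-5-methyloxolan-2-yl]propan-2-ol
Product: 7 tert-butyl{2-[(2S,5R)-2-methyl-5-(prop-1-en-2-yl)oxolan-2-yl]ethoxy}diphenylsilane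
Conditions: SOCl2, pyridine, CH2Cl2, −20 → 0 °C
Reagents that add atoms: none
Why: E2 dehydration of the tertiary alcohol through its chlorosulfite, in which pyridine should remove a methyl hydrogen and not the hindered ring C7–H, as is known for furanoid linalool oxides.

Step 6
Reactants: 7 tert-butyl{2-[(2S,5R)-2-methyl-5-(prop-1-en-2-yl)oxolan-2-yl]ethoxy}diphenylsilane
Product: 8 tert-butyl{2-[(2S,5R)-5-(3-chloroprop-1-en-2-yl)-2-methyloxolan-2-yl]ethoxy}diphenylsilane
Conditions: Ca(OCl)2, solid CO2, CH2Cl2/H2O, 0 °C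
Reagents that add atoms: calcium hypochlorite, [Ca+2].[O-]Cl.[O-]Cl
Why: Ene-type allylic chlorination of an isopropenyl group by HOCl generated in situ, which places chlorine on one CH2 of the allyl unit and regenerates the 1,1-disubstituted alkene.

Step 7
Reactants: 8 tert-butyl{2-[(2S,5R)-5-(3-chloroprop-1-en-2-yl)-2-methyloxolan-2-yl]ethoxy}diphenylsilane
Product: 9 tert-butyl[2-(RB)ethoxy]diphenylsilane
Conditions: 4-methoxyphenol, K2CO3, DMF, 50 °C
Reagents that add atoms: 4-methoxyphenol, COc1ccc(O)cc1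
Why: Williamson etherification (SN2 and SN2′ give the same product) installs an aryl allyl ether that should survive the base, organometallic, oxidant and fluoride steps ahead yet remain ionisable by zerovalent palladium, so it serves as a protected leaving group.

Step 8
Reactants: 9 tert-butyl[2-(RB)ethoxy]diphenylsilane
Product: 10 2-(RB)ethanol
Conditions: Bu4NF, THF, rt
Reagents that add atoms: none
Why: Fluoride-mediated cleavage of the silyl ether, to which the aryl ether and alkene are inert.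

Step 9
Reactants: 10 2-(RB)ethanol
Product: 11 2-(RB)acetaldehyde
Conditions: Dess–Martin periodinane, NaHCO3, CH2Cl2, 0 °C → rt
Reagents that add atoms: none
Why: Dess–Martin oxidation under buffered, non-basic conditions, which should avoid β-elimination of the ring B oxygen from the β-alkoxy aldehyde.

Step 10
Reactants: 11 2-(RB)acetaldehyde; 12 methyl propiolate
Product: 13 methyl (4S)-4-hydroxy-5-(RB)pent-2-ynoate
Conditions: Me2Zn (3 equiv), (R,R)-ProPhenol (20 mol %), Ph3PO (40 mol %), toluene, 4 °C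
Reagents that add atoms: none
Why: Zinc–ProPhenol asymmetric alkynylation of an aldehyde, with the ligand enantiomer chosen to direct the zinc alkynylide to the Re face and create C2 as S (configuration to be confirmed by Mosher analysis; the C2 epimer is a separable diastereomer).

Step 11
Reactants: 13 methyl (4S)-4-hydroxy-5-(RB)pent-2-ynoate
Product: 15 (5S)-5-(RB-methyl)furan-2(5H)-one, via Z-enoate 14 (not isolated)
Conditions: H2 (1 atm), Pd/CaCO3 poisoned with Pb(OAc)2, quinoline, EtOAc, rt; then pyridinium p-toluenesulfonate (cat.), CH2Cl2, rt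
Reagents that add atoms: none
Why: Lindlar semihydrogenation gives the Z-γ-hydroxy enoate, which should lactonise by intramolecular transesterification to the butenolide without touching C2.

Step 12
Reactants: 16 (S)-citramalic acid
Product: 17 (2S)-2-methylbutane-1,2,4-triol
Conditions: BH3·SMe2, B(OMe)3, THF, 0 °C → rt; then MeOH
Reagents that add atoms: none
Why: Borane reduction of both carboxylic acids, which does not involve the quaternary carbinol centre (the future C12).

Step 13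
Reactants: 17 (2S)-2-methylbutane-1,2,4-triol
Product: 18 2-[(4S)-2,2,4-trimethyl-1,3-dioxolan-4-yl]ethanol
Conditions: 2,2-dimethoxypropane, TsOH·H2O (cat.), acetone, rt
Reagents that add atoms: 2,2-dimethoxypropane, COC(C)(C)OC
Why: Thermodynamically controlled acetalisation, which should favour the five-membered 1,2-acetonide over the 1,3-dioxane and leave the C14 hydroxyl free.

Step 14
Reactants: 18 2-[(4S)-2,2,4-trimethyl-1,3-dioxolan-4-yl]ethanol
Product: 19 (4S)-4-(2-iodoethyl)-2,2,4-trimethyl-1,3-dioxolane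
Conditions: I2, PPh3, imidazole, CH2Cl2, 0 °C → rt
Reagents that add atoms: iodine, II
Why: Appel-type (Garegg–Samuelsson) iodination of a primary alcohol under buffered conditions that spare the acetonide.

Step 15
Reactants: 19 (4S)-4-(2-iodoethyl)-2,2,4-trimethyl-1,3-dioxolane; 15 (5S)-5-(RB-methyl)furan-2(5H)-one
Product: 22 (4R,5S)-5-(RB-methyl)-4-{2-[(4S)-2,2,4-trimethyl-1,3-dioxolan-4-yl]ethyl}oxolan-2-one, via organolithium 20 (not isolated), via cuprate 21 (not isolated)
Conditions: 19 (2.5 equiv), t-BuLi (5 equiv), Et2O, −78 °C; CuI (1.25 equiv), −40 °C; then 15, THF, −78 → −40 °C; aq. NH4Cl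
Reagents that add atoms: none
Why: Gilman cuprate 1,4-addition to a γ-substituted butenolide, where attack anti to the C2 substituent should give the trans-4,5-disubstituted lactone and so set C1 as R while forming the C1–C14 bond.

Step 16
Reactants: 22 (4R,5S)-5-(RB-methyl)-4-{2-[(4S)-2,2,4-trimethyl-1,3-dioxolan-4-yl]ethyl}oxolan-2-one
Product: 23 (4R,5S)-4-[(3S)-3,4-dihydroxy-3-methylbutyl]-5-(RB-methyl)oxolan-2-one
Conditions: AcOH/H2O (4:1), 40 °C
Reagents that add atoms: none
Why: Acid hydrolysis of the isopropylidene acetal, done before any silyl ether is present and under conditions the γ-lactone and aryl ether tolerate.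

Step 17
Reactants: 23 (4R,5S)-4-[(3S)-3,4-dihydroxy-3-methylbutyl]-5-(RB-methyl)oxolan-2-one
Product: 26 (3R,4S)-4-(TBS-oxy)-3-[(3S)-4-(TBS-oxy)-3-hydroxy-3-methylbutyl]-5-(RB)pentanoic acid, via lithium carboxylate 24 (not isolated), via silyl ester 25 (not isolated)
Conditions: LiOH·H2O, THF/H2O, rt, concentrate; TBSCl, imidazole, DMAP (cat.), DMF, 40 °C; then K2CO3, MeOH/THF/H2O, 0 °C; pH 5 work-up
Reagents that add atoms: lithium hydroxide, [Li+].[OH-]; tert-butyl(chloro)dimethylsilane, CC(C)(C)[Si](C)(C)Cl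
Why: Lactone saponification, silylation of the carboxylate and of the primary and secondary hydroxyls (TBSCl does not silylate the tertiary O12–H), and selective methanolysis of the labile silyl ester should leave O12–H as the only free hydroxyl beside the acid.

Step 18
Reactants: 26 (3R,4S)-4-(TBS-oxy)-3-[(3S)-4-(TBS-oxy)-3-hydroxy-3-methylbutyl]-5-(RB)pentanoic acid
Product: 28 (4R,7S)-7-(TBS-oxymethyl)-7-methyl-4-[(1S)-1-(TBS-oxy)-2-(RB)ethyl]oxepan-2-one, via mixed anhydride 27 (not isolated)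
Conditions: 2,4,6-Cl3C6H2COCl, Et3N, THF, rt; then slow addition to DMAP, toluene, 90 °C (2 mM)
Reagents that add atoms: none
Why: Yamaguchi lactonisation closes ring C on the only free hydroxyl, helped by the gem-disubstituted C12 (Thorpe–Ingold effect) and by heating with excess DMAP, because a tertiary alcohol is acylated slowly.

Step 19
Reactants: 28 (4R,7S)-7-(TBS-oxymethyl)-7-methyl-4-[(1S)-1-(TBS-oxy)-2-(RB)ethyl]oxepan-2-one
Product: 29 (4R,7S)-7-(hydroxymethyl)-7-methyl-4-[(1S)-1-(TBS-oxy)-2-(RB)ethyl]oxepan-2-one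
Conditions: HF·pyridine, pyridine, THF, 0 °C
Reagents that add atoms: none
Why: Selective desilylation with buffered HF·pyridine, which should cleave the primary C11 silyl ether much faster than the hindered secondary C2 one.

Step 20
Reactants: 29 (4R,7S)-7-(hydroxymethyl)-7-methyl-4-[(1S)-1-(TBS-oxy)-2-(RB)ethyl]oxepan-2-one
Product: 30 (2S,5R)-2-methyl-7-oxo-5-[(1S)-1-(TBS-oxy)-2-(RB)ethyl]oxepane-2-carbaldehyde
Conditions: Dess–Martin periodinane, NaHCO3, CH2Cl2, rt
Reagents that add atoms: none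
Why: Dess–Martin oxidation to a non-enolisable α-acyloxy aldehyde, so C12 cannot epimerise.

Step 21
Reactants: 30 (2S,5R)-2-methyl-7-oxo-5-[(1S)-1-(TBS-oxy)-2-(RB)ethyl]oxepane-2-carbaldehyde; 31 methyl phenyl sulfone
Product: 33 (4R,7S)-7-[1-hydroxy-2-(phenylsulfonyl)ethyl]-7-methyl-4-[(1S)-1-(TBS-oxy)-2-(RB)ethyl]oxepan-2-one (C11 epimers), via lithiated sulfone 32 (not isolated)
Conditions: 31 (1.3 equiv), n-BuLi (1.25 equiv), THF, −78 °C; then 30, −78 °C; AcOH quench at −78 °C
Reagents that add atoms: none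
Why: Addition of an α-sulfonyl carbanion to an aldehyde (first stage of a Julia-type sequence), chosen because at −78 °C the aldehyde should react far faster than the lactone, which an ester acylation at C11 could not guarantee; the cold acidic quench prevents acyl migration to the C11 alkoxide.

Step 22
Reactants: 33 (4R,7S)-7-[1-hydroxy-2-(phenylsulfonyl)ethyl]-7-methyl-4-[(1S)-1-(TBS-oxy)-2-(RB)ethyl]oxepan-2-one
Product: 34 (4R,7S)-7-methyl-7-[(phenylsulfonyl)acetyl]-4-[(1S)-1-(TBS-oxy)-2-(RB)ethyl]oxepan-2-one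
Conditions: Dess–Martin periodinane, NaHCO3, CH2Cl2, rt
Reagents that add atoms: none
Why: Dess–Martin oxidation of the β-hydroxy sulfone merges both C11 epimers into the β-keto sulfone that is the cyclisation precursor.

Step 23
Reactants: 34 (4R,7S)-7-methyl-7-[(phenylsulfonyl)acetyl]-4-[(1S)-1-(TBS-oxy)-2-(RB)ethyl]oxepan-2-one
Product: 35 (1R,2S,4S,7R,12S)-2-(TBS-oxy)-4,7-epoxy-11-oxo-10-(phenylsulfonyl)cembr-8(19)-en-16,12-olide (C10 epimers)
Conditions: Pd(PPh3)4 (10 mol %), 1,2-bis(diphenylphosphino)ethane (10 mol %), THF, 65 °C, syringe-pump addition of 34 over 12 h (final 1 mM)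
Reagents that add atoms: none
Why: Zerovalent palladium ionises the aryl allyl ether to a cationic η3-allyl complex of divalent palladium and 4-methoxyphenoxide, which deprotonates the β-keto sulfone (pKa about 12), and the soft C10 carbanion then attacks a CH2 terminus anti to the metal. This is a Tsuji–Trost allylic alkylation under neutral conditions, the reaction type established for 14-membered carbocycles from stabilised carbanions at high dilution and for aryl allyl ethers as leaving groups. Ring A closes by bonding C10 to one terminus of the allyl unit, so that this carbon and C8 become ring atoms and the other terminus remains the exocyclic C19 methylene; because the unit is substituted only at C8, either terminus gives the same 14-membered ring. No stereocentre of the target is created: C10 forms as an epimeric mixture that is erased in step 24. The selectivities needed are ring closure over oligomerisation, C- over O-allylation, and allylation over acyl transfer from O12 to C10. They are secured by slow addition to a dilute catalyst solution, by the reversibility of O-allylation under palladium, and by the aryloxide being the only base present, which is weaker and far less nucleophilic towards ring C than an alkoxide from a carbonate would be.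

Step 24
Reactants: 35 (1R,2S,4S,7R,12S)-2-(TBS-oxy)-4,7-epoxy-11-oxo-10-(phenylsulfonyl)cembr-8(19)-en-16,12-olide
Product: 36 (1R,2S,4S,7R,12S)-2-(TBS-oxy)-4,7-epoxy-11-oxocembr-8(19)-en-16,12-olide
Conditions: Al(Hg), THF/H2O (9:1), 0 °C → rt
Reagents that add atoms: none
Why: Reductive desulfonylation of an α-sulfonyl ketone by electron transfer from aluminium amalgam, chosen because it should leave the α-acyloxy C12–O bond intact, which a stronger one-electron reductant such as SmI2 could also cleave.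

Step 25
Reactants: 36 (1R,2S,4S,7R,12S)-2-(TBS-oxy)-4,7-epoxy-11-oxocembr-8(19)-en-16,12-olide
Product: 37 (1R,2S,4S,7R,11S,12S)-2-(TBS-oxy)-4,7-epoxy-11-hydroxycembr-8(19)-en-16,12-olide
Conditions: NaBH4, CeCl3·7H2O, MeOH/THF, −78 °C
Reagents that add atoms: none
Why: Non-chelating borohydride reduction under polar Felkin–Anh control, with the C12–O bond antiperiplanar to the incoming hydride, which passes the C20 methyl rather than C13 (a geometry that also keeps the C10–C11–C12–C13 backbone of ring A anti), so 11S is expected; low temperature suppresses acyl migration to the new alkoxide.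

Step 26
Reactants: 37 (1R,2S,4S,7R,11S,12S)-2-(TBS-oxy)-4,7-epoxy-11-hydroxycembr-8(19)-en-16,12-olide
Product: 38 (1R,2S,4S,7R,11S,12S)-2-(TBS-oxy)-11-(TES-oxy)-4,7-epoxycembr-8(19)-en-16,12-olide
Conditions: Et3SiOTf, 2,6-lutidine, CH2Cl2, −78 → 0 °C
Reagents that add atoms: triethylsilyl trifluoromethanesulfonate, CC[Si](CC)(CC)OS(=O)(=O)C(F)(F)F
Why: Silylation of the hindered secondary alcohol with a silyl triflate removes the only acidic O–H before enolate chemistry.

Step 27
Reactants: 38 (1R,2S,4S,7R,11S,12S)-2-(TBS-oxy)-11-(TES-oxy)-4,7-epoxycembr-8(19)-en-16,12-olide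
Product: 41 (1R,2S,4S,7R,11S,12S)-2-(TBS-oxy)-11-(TES-oxy)-4,7-epoxycembra-8(19),15(17)-dien-16,12-olide, via Mannich base 39 (not isolated), via ammonium iodide 40 (not isolated)
Conditions: LiN(iPr)2, THF, −78 °C; Me2N=CH2 I (Eschenmoser's salt), −78 °C → rt; then MeI, MeOH, rt; then aq. NaHCO3/CH2Cl2, rt
Reagents that add atoms: N,N-dimethylmethyleneiminium iodide, C=[N+](C)C.[I-]
Why: Eschenmoser α-methylenation of the lactone (enolate Mannich reaction at C15, N-methylation and base-induced elimination of trimethylamine), C15 being the only enolisable position now that C11 is a silyl ether.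

Step 28
Reactants: 41 (1R,2S,4S,7R,11S,12S)-2-(TBS-oxy)-11-(TES-oxy)-4,7-epoxycembra-8(19),15(17)-dien-16,12-olide
Product: 42 CNP0289823.1, (1R,2S,4S,7R,11S,12S)-4,7-epoxy-2,11-dihydroxycembra-8(19),15(17)-dien-16,12-olide
Conditions: HF·pyridine, pyridine, THF, 0 °C → rt
Reagents that add atoms: none
Why: Global desilylation under buffered acidic fluoride conditions, chosen over basic fluoride to avoid oxa-Michael addition to the α-methylene lactone and migration of the lactone to O2.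

**Compound list**

1 | geraniol, (2E)-3,7-dimethylocta-2,6-dien-1-ol | CC(C)=CCC/C(C)=C/CO | starting material
2 | (2S,3S)-2,3-epoxygeraniol | OC[C@@H]1O[C@@]1(C)CCC=C(C)C | intermediate
3 | (3S)-3,7-dimethyloct-6-ene-1,3-diol | OCC[C@@](C)(O)CCC=C(C)C | intermediate
4 | (3S)-1-[tert-butyl(diphenyl)silyl]oxy-3,7-dimethyloct-6-en-3-ol | CC(C)(C)[Si](c1ccccc1)(c1ccccc1)OCC[C@@](C)(O)CCC=C(C)C | intermediate
5 | (3S)-1-[tert-butyl(diphenyl)silyl]oxy-5-[(2S)-3,3-dimethyloxiran-2-yl]-3-methylpentan-3-ol | CC(C)(C)[Si](c1ccccc1)(c1ccccc1)OCC[C@@](C)(O)CC[C@@H]1OC1(C)C | intermediate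
6 | 2-[(2R,5S)-5-{2-[tert-butyl(diphenyl)silyl]oxyethyl}-5-methyloxolan-2-yl]propan-2-ol | CC(C)(C)[Si](c1ccccc1)(c1ccccc1)OCC[C@]1(C)CC[C@@H](O1)C(C)(C)O | intermediate
7 | tert-butyl{2-[(2S,5R)-2-methyl-5-(prop-1-en-2-yl)oxolan-2-yl]ethoxy}diphenylsilane | CC(C)(C)[Si](c1ccccc1)(c1ccccc1)OCC[C@]1(C)CC[C@@H](O1)C(C)=C | intermediate
8 | tert-butyl{2-[(2S,5R)-5-(3-chloroprop-1-en-2-yl)-2-methyloxolan-2-yl]ethoxy}diphenylsilane | CC(C)(C)[Si](c1ccccc1)(c1ccccc1)OCC[C@]1(C)CC[C@@H](O1)C(=C)CCl | intermediate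
9 | tert-butyl{2-[(2S,5R)-5-[3-(4-methoxyphenoxy)prop-1-en-2-yl]-2-methyloxolan-2-yl]ethoxy}diphenylsilane | CC(C)(C)[Si](c1ccccc1)(c1ccccc1)OCC[C@]1(C)CC[C@@H](O1)C(=C)COc1ccc(OC)cc1 | intermediate
10 | 2-[(2S,5R)-5-[3-(4-methoxyphenoxy)prop-1-en-2-yl]-2-methyloxolan-2-yl]ethanol | OCC[C@]1(C)CC[C@@H](O1)C(=C)COc1ccc(OC)cc1 | intermediate
11 | 2-[(2S,5R)-5-[3-(4-methoxyphenoxy)prop-1-en-2-yl]-2-methyloxolan-2-yl]acetaldehyde | O=CC[C@]1(C)CC[C@@H](O1)C(=C)COc1ccc(OC)cc1 | intermediate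
12 | methyl propiolate | C#CC(=O)OC | starting material
13 | methyl (4S)-4-hydroxy-5-[(2S,5R)-5-[3-(4-methoxyphenoxy)prop-1-en-2-yl]-2-methyloxolan-2-yl]pent-2-ynoate | COC(=O)C#C[C@@H](O)C[C@]1(C)CC[C@@H](O1)C(=C)COc1ccc(OC)cc1 | intermediate
14 | methyl (2Z,4S)-4-hydroxy-5-[(2S,5R)-5-[3-(4-methoxyphenoxy)prop-1-en-2-yl]-2-methyloxolan-2-yl]pent-2-enoate | COC(=O)/C=C\[C@@H](O)C[C@]1(C)CC[C@@H](O1)C(=C)COc1ccc(OC)cc1 | intermediate
15 | (5S)-5-{[(2S,5R)-5-[3-(4-methoxyphenoxy)prop-1-en-2-yl]-2-methyloxolan-2-yl]methyl}furan-2(5H)-one | O=C1C=C[C@@H](O1)C[C@]2(C)CC[C@@H](O2)C(=C)COc1ccc(OC)cc1 | intermediate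
16 | (S)-citramalic acid, (2S)-2-hydroxy-2-methylbutanedioic acid | O[C@@](C(=O)O)(C)CC(=O)O | starting material
17 | (2S)-2-methylbutane-1,2,4-triol | O[C@@](CO)(C)CCO | intermediate
18 | 2-[(4S)-2,2,4-trimethyl-1,3-dioxolan-4-yl]ethanol | OCC[C@@]1(C)COC(C)(C)O1 | intermediate
19 | (4S)-4-(2-iodoethyl)-2,2,4-trimethyl-1,3-dioxolane | ICC[C@@]1(C)COC(C)(C)O1 | intermediate
20 | {2-[(4S)-2,2,4-trimethyl-1,3-dioxolan-4-yl]ethyl}lithium | [Li]CC[C@@]1(C)COC(C)(C)O1 | intermediate
21 | lithium bis{2-[(4S)-2,2,4-trimethyl-1,3-dioxolan-4-yl]ethyl}cuprate | [Li+].C(C[C@@]1(C)COC(C)(C)O1)[Cu-]CC[C@@]1(C)COC(C)(C)O1 | intermediate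
22 | (4R,5S)-5-{[(2S,5R)-5-[3-(4-methoxyphenoxy)prop-1-en-2-yl]-2-methyloxolan-2-yl]methyl}-4-{2-[(4S)-2,2,4-trimethyl-1,3-dioxolan-4-yl]ethyl}oxolan-2-one | O=C1C[C@@H](CC[C@@]2(C)COC(C)(C)O2)[C@@H](O1)C[C@]3(C)CC[C@@H](O3)C(=C)COc1ccc(OC)cc1 | intermediate
23 | (4R,5S)-4-[(3S)-3,4-dihydroxy-3-methylbutyl]-5-{[(2S,5R)-5-[3-(4-methoxyphenoxy)prop-1-en-2-yl]-2-methyloxolan-2-yl]methyl}oxolan-2-one | O=C1C[C@@H](CC[C@](C)(O)CO)[C@@H](O1)C[C@]2(C)CC[C@@H](O2)C(=C)COc1ccc(OC)cc1 | intermediate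
24 | lithium (3R,4S)-3-[(3S)-3,4-dihydroxy-3-methylbutyl]-4-hydroxy-5-(RB)pentanoate | [Li+].[O-]C(=O)C[C@@H](CC[C@](C)(O)CO)[C@@H](O)C[C@]1(C)CC[C@@H](O1)C(=C)COc1ccc(OC)cc1 | intermediate
25 | tert-butyldimethylsilyl (3R,4S)-4-(TBS-oxy)-3-[(3S)-4-(TBS-oxy)-3-hydroxy-3-methylbutyl]-5-(RB)pentanoate | CC(C)(C)[Si](C)(C)OC(=O)C[C@@H](CC[C@](C)(O)CO[Si](C)(C)C(C)(C)C)[C@@H](O[Si](C)(C)C(C)(C)C)C[C@]1(C)CC[C@@H](O1)C(=C)COc1ccc(OC)cc1 | intermediate
26 | (3R,4S)-4-(TBS-oxy)-3-[(3S)-4-(TBS-oxy)-3-hydroxy-3-methylbutyl]-5-(RB)pentanoic acid | OC(=O)C[C@@H](CC[C@](C)(O)CO[Si](C)(C)C(C)(C)C)[C@@H](O[Si](C)(C)C(C)(C)C)C[C@]1(C)CC[C@@H](O1)C(=C)COc1ccc(OC)cc1 | intermediate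
27 | mixed anhydride of acid 26 with 2,4,6-trichlorobenzoic acid | O=C(OC(=O)c1c(Cl)cc(Cl)cc1Cl)C[C@@H](CC[C@](C)(O)CO[Si](C)(C)C(C)(C)C)[C@@H](O[Si](C)(C)C(C)(C)C)C[C@]1(C)CC[C@@H](O1)C(=C)COc1ccc(OC)cc1 | intermediate
28 | (4R,7S)-7-(TBS-oxymethyl)-7-methyl-4-[(1S)-1-(TBS-oxy)-2-(RB)ethyl]oxepan-2-one | C1C(=O)O[C@@](CO[Si](C)(C)C(C)(C)C)(C)CC[C@H]1[C@@H](O[Si](C)(C)C(C)(C)C)C[C@]1(C)CC[C@@H](O1)C(=C)COc1ccc(OC)cc1 | intermediate
29 | (4R,7S)-7-(hydroxymethyl)-7-methyl-4-[(1S)-1-(TBS-oxy)-2-(RB)ethyl]oxepan-2-one | C1C(=O)O[C@@](CO)(C)CC[C@H]1[C@@H](O[Si](C)(C)C(C)(C)C)C[C@]1(C)CC[C@@H](O1)C(=C)COc1ccc(OC)cc1 | intermediate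
30 | (2S,5R)-2-methyl-7-oxo-5-[(1S)-1-(TBS-oxy)-2-(RB)ethyl]oxepane-2-carbaldehyde | C1C(=O)O[C@@](C=O)(C)CC[C@H]1[C@@H](O[Si](C)(C)C(C)(C)C)C[C@]1(C)CC[C@@H](O1)C(=C)COc1ccc(OC)cc1 | intermediate
31 | methyl phenyl sulfone | CS(=O)(=O)c1ccccc1 | starting material
32 | [(phenylsulfonyl)methyl]lithium | [Li]CS(=O)(=O)c1ccccc1 | intermediate
33 | (4R,7S)-7-[1-hydroxy-2-(phenylsulfonyl)ethyl]-7-methyl-4-[(1S)-1-(TBS-oxy)-2-(RB)ethyl]oxepan-2-one, C11 epimers | C1C(=O)O[C@@](C(O)CS(=O)(=O)c2ccccc2)(C)CC[C@H]1[C@@H](O[Si](C)(C)C(C)(C)C)C[C@]1(C)CC[C@@H](O1)C(=C)COc1ccc(OC)cc1 | intermediate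
34 | (4R,7S)-7-methyl-7-[(phenylsulfonyl)acetyl]-4-[(1S)-1-(TBS-oxy)-2-(RB)ethyl]oxepan-2-one (seco precursor) | C1C(=O)O[C@@](C(=O)CS(=O)(=O)c2ccccc2)(C)CC[C@H]1[C@@H](O[Si](C)(C)C(C)(C)C)C[C@]1(C)CC[C@@H](O1)C(=C)COc1ccc(OC)cc1 | intermediate
35 | (1R,2S,4S,7R,12S)-2-(TBS-oxy)-4,7-epoxy-11-oxo-10-(phenylsulfonyl)cembr-8(19)-en-16,12-olide, C10 epimers | C1C(=O)O[C@@]2(C)CC[C@H]1[C@@H](O[Si](C)(C)C(C)(C)C)C[C@]1(C)CC[C@@H](O1)C(=C)CC(S(=O)(=O)c1ccccc1)C2=O | intermediate
36 | (1R,2S,4S,7R,12S)-2-(TBS-oxy)-4,7-epoxy-11-oxocembr-8(19)-en-16,12-olide | C1C(=O)O[C@@]2(C)CC[C@H]1[C@@H](O[Si](C)(C)C(C)(C)C)C[C@]1(C)CC[C@@H](O1)C(=C)CCC2=O | intermediate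
37 | (1R,2S,4S,7R,11S,12S)-2-(TBS-oxy)-4,7-epoxy-11-hydroxycembr-8(19)-en-16,12-olide | C1C(=O)O[C@@]2(C)CC[C@H]1[C@@H](O[Si](C)(C)C(C)(C)C)C[C@]1(C)CC[C@@H](O1)C(=C)CC[C@@H]2O | intermediate
38 | (1R,2S,4S,7R,11S,12S)-2-(TBS-oxy)-11-(TES-oxy)-4,7-epoxycembr-8(19)-en-16,12-olide | C1C(=O)O[C@@]2(C)CC[C@H]1[C@@H](O[Si](C)(C)C(C)(C)C)C[C@]1(C)CC[C@@H](O1)C(=C)CC[C@@H]2O[Si](CC)(CC)CC | intermediate
39 | 15-(dimethylaminomethyl) derivative of 38, C15 epimers | CN(C)CC1C(=O)O[C@@]2(C)CC[C@H]1[C@@H](O[Si](C)(C)C(C)(C)C)C[C@]1(C)CC[C@@H](O1)C(=C)CC[C@@H]2O[Si](CC)(CC)CC | intermediate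
40 | 15-(trimethylammoniomethyl) derivative of 38, iodide, C15 epimers | C[N+](C)(C)CC1C(=O)O[C@@]2(C)CC[C@H]1[C@@H](O[Si](C)(C)C(C)(C)C)C[C@]1(C)CC[C@@H](O1)C(=C)CC[C@@H]2O[Si](CC)(CC)CC.[I-] | intermediate
41 | (1R,2S,4S,7R,11S,12S)-2-(TBS-oxy)-11-(TES-oxy)-4,7-epoxycembra-8(19),15(17)-dien-16,12-olide | C=C1C(=O)O[C@@]2(C)CC[C@H]1[C@@H](O[Si](C)(C)C(C)(C)C)C[C@]1(C)CC[C@@H](O1)C(=C)CC[C@@H]2O[Si](CC)(CC)CC | intermediate
42 | CNP0289823.1, (1R,2S,4S,7R,11S,12S)-4,7-epoxy-2,11-dihydroxycembra-8(19),15(17)-dien-16,12-olide | C=C1C(=O)O[C@@]2(C)CC[C@H]1[C@@H](O)C[C@]1(C)CC[C@@H](O1)C(=C)CC[C@@H]2O | target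

**Step count and risks**

Total step count: 28. Longest linear sequence: 25 steps (geraniol to target: steps 1–11 and 15–28); the citramalic branch (steps 12–14) joins at step 15.

Steps most likely to fail:

1. Step 23. Ionisation of the aryl ether may be too slow at high dilution, so that intermolecular alkylation (oligomers) or acyl transfer within the enolate competes. The fallback closes the same bond without palladium. It sets out from 34: oxidative removal of the 4-methoxyphenyl group with (NH4)2Ce(NO3)6 in MeCN/H2O at 0 °C should give the allylic alcohol F1, and CBr4/PPh3 converts it into the allylic bromide F2. Slow addition of F2 to Cs2CO3 in MeCN (1 mM, rt) closes C9–C10 by direct C-alkylation of the β-keto sulfone; SN2 and SN2′ give the same product because the allyl unit is symmetric. The route is rejoined at 35.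

2. Step 18. Acylation of the hindered tertiary O12–H may be slower than intermolecular esterification or breakdown of the activated acid. The fallback activates the alcohol instead of relying on acyl-transfer catalysis. It sets out from 26: EDC·HCl and C6F5OH give the pentafluorophenyl ester F3. KN(SiMe3)2 (1 equiv) is then added at −78 °C under high dilution, so that the tertiary potassium alkoxide transacylates intramolecularly at low temperature, before silyl migration can occur. The route is rejoined at 28.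

3. Step 25. Hydride delivery to the C11 ketone may show poor facial selectivity, because the conformation of ring A rather than the acyclic model may decide. The fallback replaces substrate control by catalyst control: 36 is reduced with (R)-2-methyl-CBS-oxazaborolidine and catecholborane in toluene at −78 °C, the enantiomer of the catalyst that should give 11S when C12 acts as the large group. The route is rejoined at 37, and no new compound is formed (F0).

Further compounds
F1 | step 23 | (4R,7S)-4-[(1S)-1-(TBS-oxy)-2-[(2S,5R)-5-(3-hydroxyprop-1-en-2-yl)-2-methyloxolan-2-yl]ethyl]-7-methyl-7-[(phenylsulfonyl)acetyl]oxepan-2-one | C1C(=O)O[C@@](C(=O)CS(=O)(=O)c2ccccc2)(C)CC[C@H]1[C@@H](O[Si](C)(C)C(C)(C)C)C[C@]1(C)CC[C@@H](O1)C(=C)CO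
F2 | step 23 | (4R,7S)-4-[(1S)-2-[(2S,5R)-5-(3-bromoprop-1-en-2-yl)-2-methyloxolan-2-yl]-1-(TBS-oxy)ethyl]-7-methyl-7-[(phenylsulfonyl)acetyl]oxepan-2-one | C1C(=O)O[C@@](C(=O)CS(=O)(=O)c2ccccc2)(C)CC[C@H]1[C@@H](O[Si](C)(C)C(C)(C)C)C[C@]1(C)CC[C@@H](O1)C(=C)CBr
F3 | step 18 | pentafluorophenyl (3R,4S)-4-(TBS-oxy)-3-[(3S)-4-(TBS-oxy)-3-hydroxy-3-methylbutyl]-5-(RB)pentanoate | O=C(Oc1c(F)c(F)c(F)c(F)c1F)C[C@@H](CC[C@](C)(O)CO[Si](C)(C)C(C)(C)C)[C@@H](O[Si](C)(C)C(C)(C)C)C[C@]1(C)CC[C@@H](O1)C(=C)COc1ccc(OC)cc1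
F0 | step 25 | none | none
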